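**Plan**
Labels: lower flavan unit O1, C2, C3, C4, C4a, C5 (ketone), C6, C7, C8 (spiro), C8a; upper unit Cβ (O–CH–aryl on the C7 oxygen), Cα (C–OH), C4′ (ketone carbon on ring A); ring A = dioxygenated benzo ring, ring B = five-membered C7–O–Cβ–Cα–C8, ring C = six-membered Cα–C4′–ring A–O–C8, ring D = cyclohexadienone, ring E = flavan pyran.
Enabling feature and key cut: Cα–C8 links two fully substituted carbons and Cα carries OH beside the ring A ketone C4′, so rings B and C meet in a tertiary α-hydroxy ketone that is one of several interconvertible α-ketols; Cα–C8 is cut and C8 re-attached to C4′, giving the isomer with C4′ as aryl carbinol of a spiro dihydrobenzofuran and Cα as ketone of a six-membered pyranone.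
Further cuts: the aryl C–O bond (ring A–O–C8), then C8–C4′ and C7–O(Cβ), giving a flavan-5,8-quinone and an open-chain Cβ(OH)–Cα(=O)–C4′(OR)(2-bromoaryl) ketone; the quinone is cut at O1–C8a and C4–C4a, the ketone at Cα–C4′.
Forward order: C4 is joined to a lithiated tetramethoxybenzene, the arene is oxidised to the quinone and ring E closes by alkoxy exchange; the ketone dianion annulates the quinone (C7–O, then C8–C4′) to the pyranone, Pd closes the dihydrobenzofuran, and the shift contracts the pyranone to ring B while expanding the furan to ring C.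
Stereochemistry: C3 from methyl (S)-glycidate, C2 by Felkin–Anh reduction, Cβ from (S)-4-hydroxymandelic acid; Cβ directs C8 and C4′ in the annulation (and is expected to be the favoured, equatorial epimer of the cis-fused precursor), and C8 dictates Cα in the shift.

Key step: step 18

Remark: (S)-4-hydroxymandelic acid is taken as a purchasable single enantiomer; C4′ before step 15 and the acetal carbon of the 1-ethoxyethyl group are stereochemically undefined and of no consequence.

**Step 1**
Reactants: 1 1,2,3,5-tetramethoxybenzene; 2 methyl (2S)-oxirane-2-carboxylate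
Product: 5 methyl (2S)-2-hydroxy-3-(2,3,4,6-tetramethoxyphenyl)propanoate, via (2,3,4,6-tetramethoxyphenyl)lithium 3 (not isolated), via bromo(2,3,4,6-tetramethoxyphenyl)magnesium 4 (not isolated)
Conditions: n-BuLi, THF, 0 °C; MgBr2·OEt2, −40 °C; CuI (10 mol %), then 2, −40 → −10 °C
Reagents that add atoms: none
Why: Directed ortho-lithiation removes the only proton flanked by two methoxy groups, and the derived Grignard reagent under CuI catalysis should open the glycidate at its CH2 carbon (SN2 epoxide opening) faster than it attacks the ester in the cold, so the glycidate stereocentre is carried unchanged into the later C3.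

**Step 2**
Reactants: 5 methyl (2S)-2-hydroxy-3-(2,3,4,6-tetramethoxyphenyl)propanoate
Product: 6 methyl (2S)-2-[(tert-butyldimethylsilyl)oxy]-3-(2,3,4,6-tetramethoxyphenyl)propanoate
Conditions: TBSCl, imidazole, DMF, 23 °C
Reagents that add atoms: tert-butyldimethylsilyl chloride, CC(C)(C)[Si](C)(C)Cl
Why: Routine silylation of a secondary alcohol installs the bulky, non-chelating group that the later Felkin–Anh reduction needs.

**Step 3**
Reactants: 6 methyl (2S)-2-[(tert-butyldimethylsilyl)oxy]-3-(2,3,4,6-tetramethoxyphenyl)propanoate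
Product: 7 (2S)-2-[(tert-butyldimethylsilyl)oxy]-N-methoxy-N-methyl-3-(2,3,4,6-tetramethoxyphenyl)propanamide
Conditions: MeNH(OMe)·HCl, i-PrMgCl, THF, −20 → 0 °C
Reagents that add atoms: N,O-dimethylhydroxylamine hydrochloride, CNOC.Cl
Why: Aminolysis of the ester by the magnesium amide (Weinreb amide formation) is not basic enough to epimerise the α-silyloxy centre.

**Step 4**
Reactants: 7 (2S)-2-[(tert-butyldimethylsilyl)oxy]-N-methoxy-N-methyl-3-(2,3,4,6-tetramethoxyphenyl)propanamide; 8 1-bromo-4-(methoxymethoxy)benzene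
Product: 10 (2S)-2-[(tert-butyldimethylsilyl)oxy]-1-[4-(methoxymethoxy)phenyl]-3-(2,3,4,6-tetramethoxyphenyl)propan-1-one, via [4-(methoxymethoxy)phenyl]lithium 9 (not isolated)
Conditions: 8, n-BuLi, THF, −78 °C; then 7, −78 → −40 °C
Reagents that add atoms: none
Why: Bromine–lithium exchange gives the aryllithium, which adds once to the amide through the stable chelated tetrahedral intermediate (Weinreb ketone synthesis).

**Step 5**
Reactants: 10 (2S)-2-[(tert-butyldimethylsilyl)oxy]-1-[4-(methoxymethoxy)phenyl]-3-(2,3,4,6-tetramethoxyphenyl)propan-1-one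
Product: 11 (1S,2S)-2-[(tert-butyldimethylsilyl)oxy]-1-[4-(methoxymethoxy)phenyl]-3-(2,3,4,6-tetramethoxyphenyl)propan-1-ol
Conditions: LiBH(s-Bu)3, THF, −78 °C
Reagents that add atoms: none
Why: The bulky hydride attacks the non-chelated α-silyloxy ketone in the Felkin–Anh sense (silyloxy group anti to the incoming hydride), which should give the syn (1S,2S) alcohol whose carbinol carbon becomes C2.

**Step 6**
Reactants: 11 (1S,2S)-2-[(tert-butyldimethylsilyl)oxy]-1-[4-(methoxymethoxy)phenyl]-3-(2,3,4,6-tetramethoxyphenyl)propan-1-ol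
Product: 12 3-{(2S,3S)-2-[(tert-butyldimethylsilyl)oxy]-3-hydroxy-3-[4-(methoxymethoxy)phenyl]propyl}-2,6-dimethoxycyclohexa-2,5-diene-1,4-dione
Conditions: (NH4)2Ce(NO3)6, MeCN/H2O, 0 °C
Reagents that add atoms: water, O
Why: Oxidative demethylation of the only para-disposed methoxy pair by tetravalent cerium should give the 2,6-dimethoxy-1,4-benzoquinone, the far less electron-rich aryl acetal and the silyl ether surviving the short cold reaction.

**Step 7**
Reactants: 12 3-{(2S,3S)-2-[(tert-butyldimethylsilyl)oxy]-3-hydroxy-3-[4-(methoxymethoxy)phenyl]propyl}-2,6-dimethoxycyclohexa-2,5-diene-1,4-dione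
Product: 13 (2S,3S)-3-[(tert-butyldimethylsilyl)oxy]-7-methoxy-2-[4-(methoxymethoxy)phenyl]-3,4-dihydro-2H-chromene-5,8-dione
Conditions: 10-camphorsulfonic acid (5 mol %), 4 Å molecular sieves, toluene, 23 → 40 °C
Reagents that add atoms: none
Why: Acid-catalysed intramolecular alkoxy exchange (addition–elimination at the methoxy-bearing quinone carbon next to the side chain, 6-endo-trig) closes ring E with retention at C2 to give the 2,3-cis flavan quinone, and acid instead of base avoids 1,2-migration of the silyl group.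

**Step 8**
Reactants: 14 2-bromo-4,6-dimethoxybenzaldehyde
Product: 15 2-bromo-4,6-dihydroxybenzaldehyde
Conditions: BBr3, CH2Cl2, −78 → 23 °C
Reagents that add atoms: none
Why: Lewis-acid demethylation cleaves both aryl methyl ethers without touching the aryl bromide or the aldehyde.

**Step 9**
Reactants: 15 2-bromo-4,6-dihydroxybenzaldehyde
Product: 16 2-bromo-4,6-bis(methoxymethoxy)benzaldehyde
Conditions: MOMCl, i-Pr2NEt, CH2Cl2, 0 → 40 °C
Reagents that add atoms: chloromethyl methyl ether, COCCl
Why: O-Alkylation of both phenols gives base-stable acetals that can be removed by acid at the end.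

**Step 10**
Reactants: 16 2-bromo-4,6-bis(methoxymethoxy)benzaldehyde
Product: 17 [2-bromo-4,6-bis(methoxymethoxy)phenyl](tributylstannyl)methanol
Conditions: Bu3SnH, LiN(i-Pr)2, THF, 0 °C; then 16, −78 °C
Reagents that add atoms: tributylstannane, CCCC[SnH](CCCC)CCCC
Why: The stannyl anion adds to the aldehyde carbonyl at −78 °C much faster than it attacks the aryl bromide (carbonyl stannylation); the new centre is racemic and is erased later by enolisation.

**Step 11**
Reactants: 17 [2-bromo-4,6-bis(methoxymethoxy)phenyl](tributylstannyl)methanol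
Product: 18 {[2-bromo-4,6-bis(methoxymethoxy)phenyl](1-ethoxyethoxy)methyl}tributylstannane
Conditions: ethyl vinyl ether, pyridinium p-toluenesulfonate (5 mol %), CH2Cl2, 0 → 23 °C
Reagents that add atoms: ethyl vinyl ether, C=COCC
Why: Acid-catalysed addition of the alcohol to the vinyl ether gives an acetal that stabilises the later α-alkoxy organolithium by chelation and is far more acid-labile than the aryl methoxymethyl and silyl ethers.

**Step 12**
Reactants: 19 (2S)-2-hydroxy-2-(4-hydroxyphenyl)acetic acid
Product: 20 (2S)-2-hydroxy-2-(4-hydroxyphenyl)-N-methoxy-N-methylacetamide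
Conditions: MeNH(OMe)·HCl, N-(3-dimethylaminopropyl)-N′-ethylcarbodiimide hydrochloride, 1-hydroxybenzotriazole, N-methylmorpholine, CH2Cl2/DMF, 0 → 23 °C
Reagents that add atoms: N,O-dimethylhydroxylamine hydrochloride, CNOC.Cl
Why: Carbodiimide amidation via the active ester acylates the amine in preference to the hydroxyl groups and does not disturb the benzylic stereocentre.

**Step 13**
Reactants: 20 (2S)-2-hydroxy-2-(4-hydroxyphenyl)-N-methoxy-N-methylacetamide
Product: 21 (2S)-2-hydroxy-N-methoxy-2-[4-(methoxymethoxy)phenyl]-N-methylacetamide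
Conditions: MOMCl (1.1 equiv), K2CO3, acetone, 0 → 23 °C
Reagents that add atoms: chloromethyl methyl ether, COCCl
Why: K2CO3 deprotonates only the phenol, so the Williamson alkylation is selective for the phenolic oxygen.

**Step 14**
Reactants: 18 {[2-bromo-4,6-bis(methoxymethoxy)phenyl](1-ethoxyethoxy)methyl}tributylstannane; 21 (2S)-2-hydroxy-N-methoxy-2-[4-(methoxymethoxy)phenyl]-N-methylacetamide
Product: 23 (1S)-3-[2-bromo-4,6-bis(methoxymethoxy)phenyl]-3-(1-ethoxyethoxy)-1-hydroxy-1-[4-(methoxymethoxy)phenyl]propan-2-one, via [2-bromo-4,6-bis(methoxymethoxy)phenyl](1-ethoxyethoxy)methyllithium 22 (not isolated)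
Conditions: 18, MeLi, THF, −78 °C; then 21 pretreated with LiN(SiMe3)2 (1.0 equiv), −78 → −30 °C
Reagents that add atoms: none
Why: Tin–lithium exchange with MeLi, which is far slower than n-BuLi in bromine–lithium exchange with the aryl bromide at −78 °C, gives the chelated α-alkoxybenzyllithium, which acylates once on the Weinreb amide (Weinreb ketone synthesis) while the lithium alkoxide shields Cβ, so Cβ stays S.

**Step 15**
Reactants: 23 (1S)-3-[2-bromo-4,6-bis(methoxymethoxy)phenyl]-3-(1-ethoxyethoxy)-1-hydroxy-1-[4-(methoxymethoxy)phenyl]propan-2-one; 13 (2S,3S)-3-[(tert-butyldimethylsilyl)oxy]-7-methoxy-2-[4-(methoxymethoxy)phenyl]-3,4-dihydro-2H-chromene-5,8-dione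
Product: 26 tricyclic quinol (flavan 2S,3S; pyran-3-one fused at C7–O and C8; Cβ S; C4′ S bearing 1-ethoxyethoxy and the bromoaryl group; C8 S bearing OH), via dilithio alkoxide enolate of the hydroxy ketone 24 (not isolated), via quinone-tethered lithium enolate 25 (not isolated)
Conditions: LiN(SiMe3)2 (2.1 equiv), THF, −78 °C; then 13, −78 → −40 °C; pH 7 buffer
Reagents that add atoms: none
Why: Proposed new method: two equivalents of base should remove the hydroxyl proton and then the C4′–H on the side remote from the alkoxide (α′-deprotonation, as in dianions of α-hydroxy ketones), so Cβ is never enolised; the alkoxide replaces the C7 methoxy group by addition–elimination and the tethered enolate then adds to the adjacent, non-vinylogous quinone carbonyl C8 (6-exo-trig aldol) with the Cβ aryl group equatorial and anti to the axial bromoaryl group, which fixes the attacked face of C8 and with it C4′; the closest known reactions are the alkoxy exchange of 2-methoxy-1,4-benzoquinones and the 1,2-addition of lithium enolates and organolithiums to the more electrophilic carbonyl of 2,6-dialkoxy-1,4-benzoquinones.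

**Step 16**
Reactants: 26 tricyclic quinol
Product: 27 spiro dihydrobenzofuran with C4′ 1-ethoxyethyl ether (flavan 2S,3S; Cβ S; C4′ S; C8 S)
Conditions: Pd(OAc)2 (5 mol %), 2-(di-tert-butylphosphino)-1,1′-binaphthyl (6 mol %), Cs2CO3, toluene, 60 °C
Reagents that add atoms: none
Why: Intramolecular Pd-catalysed aryl ether formation (Buchwald-type etherification) suits a tertiary alkoxide, which has no β-hydrogen on the carbinol carbon, and only the quinol with bromoaryl group and hydroxyl syn can close the five-membered ring, while a retro-aldol merely returns the tethered enolate, which recloses.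

**Step 17**
Reactants: 27 spiro dihydrobenzofuran with C4′ 1-ethoxyethyl ether
Product: 28 iso-α-ketol precursor: spiro 3-hydroxy-2,3-dihydrobenzofuran bridged by a pyran-3-one with free C4′–OH (flavan 2S,3S; Cβ S; C4′ S; C8 S)
Conditions: pyridinium p-toluenesulfonate (0.2 equiv), MeOH/CH2Cl2, 0 → 23 °C
Reagents that add atoms: none
Why: Transacetalisation removes the very labile 1-ethoxyethyl acetal at an acidity that should leave aryl methoxymethyl ethers, the secondary silyl ether and the vinylogous ester oxygens of ring D untouched.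

**Step 18**
Reactants: 28 iso-α-ketol precursor
Product: 29 protected target with free Cα–OH (flavan 2S,3S; Cβ S; Cα R; C8 S)
Conditions: Sc(OTf)3 (15 mol %), toluene, 40 °C
Reagents that add atoms: none
Why: Sc(OTf)3 binds the tertiary hydroxyl and the neighbouring pyranone carbonyl in a five-membered chelate, which polarises the carbonyl and lines up the C4′–C8 bond with its π* orbital; C8 then moves suprafacially from C4′ to the carbonyl carbon while the proton passes to the former carbonyl oxygen, so that carbon becomes the carbinol Cα and C4′ becomes the ring A ketone. This is an α-ketol (acyloin) rearrangement of the 1-acylcycloalkanol type, as in the D-homo rearrangement of 17-hydroxy-20-keto steroids. Ring B is formed by contraction of the pyranone (the migrating C8 stays bonded to C7 and leaves C4′ outside that ring, six to five) and ring C by expansion of the dihydrobenzofuran (Cα is inserted between C8 and C4′, five to six), both through the same 1,2-shift and not through an end-to-end closure. The one new stereocentre, Cα, is set by C8, which migrates with retention onto the only carbonyl face the cis-fused bicycle offers, so the hydroxyl ends up cis to C8a; Cβ is untouched because no enolising base is present. The step needs C8 and not the ring A aryl group to end up on Cα and the equilibrium to lie on the product side: the ketol isomers interconvert under the Lewis acid and only the target skeleton has its ketone conjugated with the electron-rich ring A, so it should be the thermodynamic sink.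

**Step 19**
Reactants: 29 protected target with free Cα–OH
Product: 30 target CNP0170480.5 (flavan 2S,3S; Cβ S; Cα R; C8 S)
Conditions: CF3CO2H/H2O/CH2Cl2 (10:1:10), 0 → 23 °C
Reagents that add atoms: none
Why: Aqueous acid hydrolyses the four aryl methoxymethyl acetals and the secondary silyl ether in one operation, without alcohol (which could exchange the vinylogous ester oxygens) and without base (which would provoke retro-aldol or ketol shifts at the tertiary α-hydroxy ketone).

**Compound list**
1 | 1,2,3,5-tetramethoxybenzene | COc1cc(OC)c(OC)c(OC)c1 | starting material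
2 | methyl (2S)-oxirane-2-carboxylate | COC(=O)[C@@H]1CO1 | starting material
3 | (2,3,4,6-tetramethoxyphenyl)lithium | COc1cc(OC)c(OC)c(OC)c1[Li] | intermediate
4 | bromo(2,3,4,6-tetramethoxyphenyl)magnesium | COc1cc(OC)c(OC)c(OC)c1[Mg]Br | intermediate
5 | methyl (2S)-2-hydroxy-3-(2,3,4,6-tetramethoxyphenyl)propanoate | COc1cc(OC)c(OC)c(OC)c1C[C@H](O)C(=O)OC | intermediate
6 | methyl (2S)-2-[(tert-butyldimethylsilyl)oxy]-3-(2,3,4,6-tetramethoxyphenyl)propanoate | COc1cc(OC)c(OC)c(OC)c1C[C@H](O[Si](C)(C)C(C)(C)C)C(=O)OC | intermediate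
7 | (2S)-2-[(tert-butyldimethylsilyl)oxy]-N-methoxy-N-methyl-3-(2,3,4,6-tetramethoxyphenyl)propanamide | COc1cc(OC)c(OC)c(OC)c1C[C@H](O[Si](C)(C)C(C)(C)C)C(=O)N(C)OC | intermediate
8 | 1-bromo-4-(methoxymethoxy)benzene | COCOc1ccc(Br)cc1 | starting material
9 | [4-(methoxymethoxy)phenyl]lithium | COCOc1ccc([Li])cc1 | intermediate
10 | (2S)-2-[(tert-butyldimethylsilyl)oxy]-1-[4-(methoxymethoxy)phenyl]-3-(2,3,4,6-tetramethoxyphenyl)propan-1-one | COc1cc(OC)c(OC)c(OC)c1C[C@H](O[Si](C)(C)C(C)(C)C)C(=O)c1ccc(OCOC)cc1 | intermediate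
11 | (1S,2S)-2-[(tert-butyldimethylsilyl)oxy]-1-[4-(methoxymethoxy)phenyl]-3-(2,3,4,6-tetramethoxyphenyl)propan-1-ol | COc1cc(OC)c(OC)c(OC)c1C[C@H](O[Si](C)(C)C(C)(C)C)[C@H](c1ccc(OCOC)cc1)O | intermediate
12 | 3-{(2S,3S)-2-[(tert-butyldimethylsilyl)oxy]-3-hydroxy-3-[4-(methoxymethoxy)phenyl]propyl}-2,6-dimethoxycyclohexa-2,5-diene-1,4-dione | COC1=CC(=O)C(C[C@H](O[Si](C)(C)C(C)(C)C)[C@H](c2ccc(OCOC)cc2)O)=C(OC)C1=O | intermediate
13 | (2S,3S)-3-[(tert-butyldimethylsilyl)oxy]-7-methoxy-2-[4-(methoxymethoxy)phenyl]-3,4-dihydro-2H-chromene-5,8-dione | O=C1C=C(OC)C(=O)C2=C1C[C@H](O[Si](C)(C)C(C)(C)C)[C@H](c1ccc(OCOC)cc1)O2 | intermediate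
14 | 2-bromo-4,6-dimethoxybenzaldehyde | COc1cc(OC)c(C=O)c(Br)c1 | starting material
15 | 2-bromo-4,6-dihydroxybenzaldehyde | Oc1cc(O)c(C=O)c(Br)c1 | intermediate
16 | 2-bromo-4,6-bis(methoxymethoxy)benzaldehyde | COCOc1cc(OCOC)c(C=O)c(Br)c1 | intermediate
17 | [2-bromo-4,6-bis(methoxymethoxy)phenyl](tributylstannyl)methanol (racemic) | CCCC[Sn](CCCC)(CCCC)C(O)c1c(OCOC)cc(OCOC)cc1Br | intermediate
18 | {[2-bromo-4,6-bis(methoxymethoxy)phenyl](1-ethoxyethoxy)methyl}tributylstannane (diastereomer mixture) | CCCC[Sn](CCCC)(CCCC)C(OC(C)OCC)c1c(OCOC)cc(OCOC)cc1Br | intermediate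
19 | (2S)-2-hydroxy-2-(4-hydroxyphenyl)acetic acid, (S)-4-hydroxymandelic acid | O[C@@H](c1ccc(O)cc1)C(=O)O | starting material
20 | (2S)-2-hydroxy-2-(4-hydroxyphenyl)-N-methoxy-N-methylacetamide | O[C@@H](c1ccc(O)cc1)C(=O)N(C)OC | intermediate
21 | (2S)-2-hydroxy-N-methoxy-2-[4-(methoxymethoxy)phenyl]-N-methylacetamide | O[C@@H](c1ccc(OCOC)cc1)C(=O)N(C)OC | intermediate
22 | [2-bromo-4,6-bis(methoxymethoxy)phenyl](1-ethoxyethoxy)methyllithium | [Li]C(OC(C)OCC)c1c(OCOC)cc(OCOC)cc1Br | intermediate
23 | (1S)-3-[2-bromo-4,6-bis(methoxymethoxy)phenyl]-3-(1-ethoxyethoxy)-1-hydroxy-1-[4-(methoxymethoxy)phenyl]propan-2-one (C1 = Cβ, C2 = Cα, C3 = C4′; mixture at C3 and at the acetal carbon) | O[C@@H](c1ccc(OCOC)cc1)C(=O)C(OC(C)OCC)c1c(OCOC)cc(OCOC)cc1Br | intermediate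
24 | dilithio alkoxide enolate of 23 (Cβ–O–Li and Cα=C4′ enolate) | [Li+].[Li+].[O-][C@@H](c1ccc(OCOC)cc1)C([O-])=C(OC(C)OCC)c1c(OCOC)cc(OCOC)cc1Br | intermediate
25 | lithium enolate tethered to the flavan quinone through C7–O–Cβ | [Li+].O=C1C=C(O[C@@H](c2ccc(OCOC)cc2)C([O-])=C(OC(C)OCC)c2c(OCOC)cc(OCOC)cc2Br)C(=O)C2=C1C[C@H](O[Si](C)(C)C(C)(C)C)[C@H](c1ccc(OCOC)cc1)O2 | intermediate
26 | tricyclic quinol: (2S,3S)-flavan unit whose ring D is an 8-hydroxy dienone, fused at C7–O and C8 to a pyran-3-one; Cβ S (H, 4-(methoxymethoxy)phenyl), Cα ketone, C4′ S (1-ethoxyethoxy, 2-bromo-4,6-bis(methoxymethoxy)phenyl), C8 S (OH) | O=C1C=C2O[C@@H](c3ccc(OCOC)cc3)C(=O)[C@](OC(C)OCC)(c3c(OCOC)cc(OCOC)cc3Br)[C@@]2(O)C2=C1C[C@H](O[Si](C)(C)C(C)(C)C)[C@H](c1ccc(OCOC)cc1)O2 | intermediate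
27 | spiro dihydrobenzofuran (ring A–O–C8 closed) bridged by the pyran-3-one, C4′–O–CH(CH3)OEt; flavan 2S,3S, Cβ S, C4′ S, C8 S | O=C1C=C2O[C@@H](c3ccc(OCOC)cc3)C(=O)[C@]3(OC(C)OCC)c4c(OCOC)cc(OCOC)cc4O[C@]23C2=C1C[C@H](O[Si](C)(C)C(C)(C)C)[C@H](c1ccc(OCOC)cc1)O2 | intermediate
28 | iso-α-ketol precursor: spiro 3-hydroxy-2,3-dihydrobenzofuran bridged by a pyran-3-one, free C4′–OH; flavan 2S,3S, Cβ S, C4′ S, C8 S | O=C1C=C2O[C@@H](c3ccc(OCOC)cc3)C(=O)[C@]3(O)c4c(OCOC)cc(OCOC)cc4O[C@]23C2=C1C[C@H](O[Si](C)(C)C(C)(C)C)[C@H](c1ccc(OCOC)cc1)O2 | intermediate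
29 | protected target (four methoxymethyl ethers, C3 silyl ether, free Cα–OH); flavan 2S,3S, Cβ S, Cα R, C8 S | O=C1C=C2O[C@@H](c3ccc(OCOC)cc3)[C@]3(O)C(=O)c4c(OCOC)cc(OCOC)cc4O[C@]23C2=C1C[C@H](O[Si](C)(C)C(C)(C)C)[C@H](c1ccc(OCOC)cc1)O2 | intermediate
30 | CNP0170480.5; flavan 2S,3S, Cβ S, Cα R, C8 S | O=C1C=C2O[C@@H](c3ccc(O)cc3)[C@]3(O)C(=O)c4c(O)cc(O)cc4O[C@]23C2=C1C[C@H](O)[C@H](c1ccc(O)cc1)O2 | target

**Step count and risks**
Total: 19 steps. Longest linear sequence: 12 steps (steps 1–7, then 15–19).

Step 15 (annulation). The second deprotonation may occur at Cβ instead of C4′, or the dianion may reduce the quinone by electron transfer. Either would erase the Cβ configuration before C8 is formed and give poor facial selectivity at the spiro centre, or no bond at all between the two fully substituted carbons. Fallback with known reactions, from 23 and 13 back to 26: 23 is converted into its sodium alkoxide (NaH, THF, −20 °C) and exchanged onto 13 by addition–elimination at C7 to give the tethered ketone F1, which is isolated. F1 is then closed by a reversible amine-base aldol (DBU, MeCN, 0 °C), in which only the C4′ enolate can form a ring. Under these equilibrating conditions Cβ no longer controls C8, so 26 would have to be separated from the series with the opposite spiro configuration and that series re-equilibrated.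

Step 18 (ketol shift). The ring A aryl group may migrate in place of C8, the mixture may stall among ketol isomers, or the Lewis acid may strip acetals before the shift is complete. Fallback, from 28 to 30: the protecting groups are removed first (CF3CO2H/H2O/CH2Cl2, 0 °C) to give the fully deprotected iso-ketol F2. F2 is then equilibrated in a neutral buffered medium (phosphate buffer pH 7.4/MeCN, 40 °C), a mild acyloin rearrangement in which the free peri hydroxyl of ring A can hydrogen-bond the new ketone and add to the driving force. This arrives directly at 30.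

Step 19 (global deprotection). Acid may ionise the two benzylic C–O bonds (C2–O1 and Cβ–O), which would epimerise or open rings B and E before all four acetals are cleaved. Fallback, from 29 to 30, in two orthogonal stages: fluoride first (HF·pyridine, pyridine/THF, 0 °C) to give the desilylated tetrakis(methoxymethyl) ether F3, then soft Lewis acid and thiol (ZnBr2, n-PrSH, CH2Cl2, 0 °C, minutes), which transfers the methoxymethyl groups to sulfur without a Brønsted acid.

**Further compounds**
F1 | step 15 | (2S,3S)-7-{(1S)-3-[2-bromo-4,6-bis(methoxymethoxy)phenyl]-3-(1-ethoxyethoxy)-1-[4-(methoxymethoxy)phenyl]-2-oxopropoxy}-3-[(tert-butyldimethylsilyl)oxy]-2-[4-(methoxymethoxy)phenyl]-3,4-dihydro-2H-chromene-5,8-dione (tethered ketone) | O=C1C=C(O[C@@H](c2ccc(OCOC)cc2)C(=O)C(OC(C)OCC)c2c(OCOC)cc(OCOC)cc2Br)C(=O)C2=C1C[C@H](O[Si](C)(C)C(C)(C)C)[C@H](c1ccc(OCOC)cc1)O2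
F2 | step 18 | fully deprotected iso-α-ketol (spiro 3-hydroxy-2,3-dihydrobenzofuran bridged by a pyran-3-one; flavan 2S,3S, Cβ S, C4′ S, C8 S) | O=C1C=C2O[C@@H](c3ccc(O)cc3)C(=O)[C@]3(O)c4c(O)cc(O)cc4O[C@]23C2=C1C[C@H](O)[C@H](c1ccc(O)cc1)O2
F3 | step 19 | desilylated tetrakis(methoxymethyl) ether of the target (free C3–OH and Cα–OH) | O=C1C=C2O[C@@H](c3ccc(OCOC)cc3)[C@]3(O)C(=O)c4c(OCOC)cc(OCOC)cc4O[C@]23C2=C1C[C@H](O)[C@H](c1ccc(OCOC)cc1)O2
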